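**Retrosynthetic overview**
- The C17 hydroxyl comes from the former C9 carbonyl oxygen: the target is the 1,3-allylic transposition product of a C9 tertiary allylic alcohol bearing an 8(17)-exo-methylene; the butenolide comes from a 3-substituted furan (singlet oxygen).
- The C9–C11 bond is made by adding a 2-(furan-3-yl)ethyl cerium reagent to the C9 carbonyl of a cis-fused ene-dione while C6 is masked in the same pot as its C17-deprotonated dienolate; the C6 and C2 carbinols come from a kinetic hydride and a dissolving-metal reduction.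
- Ring A, the cis C5/C10 pair and the gem-dimethyl carbon come from one catalytic enantioselective Diels–Alder reaction that desymmetrises 2,6-dimethyl-1,4-benzoquinone with the silyl dienol ether of mesityl oxide.
- Ring order: ring B arrives as the quinone (from 2,6-dimethylphenol), ring A is closed by the cycloaddition, the butenolide is unveiled in the penultimate step.

Convention: labdane numbering (C1–C10 decalin, C11–C12 chain, C13–C16 furan/butenolide, C17 on C8, methyl C20 on C10); β is the face of the C10 methyl. The target is (2S,5R,6S,10S), i.e. cis-fused (5β-H), 2α-OH, 6α-OH.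

Assumption: the facial sense of the oxazaborolidinium catalyst in step 3 is taken from the usual α-C–H···O binding model, which points to the (R)-catalyst; should the adduct prove antipodal, the (S)-catalyst is used and nothing else changes.

**Step 1**
Reactants: 1 xylenol (2,6-dimethylphenol)
Product: 2 dimethylquinone (2,6-dimethyl-1,4-benzoquinone)
Conditions: O2 (1 atm), Co(salen) [Co(C16H14N2O2)] (5 mol %), DMF, 25 °C
Reagents that add atoms: dioxygen, O=O
Why: Cobalt–salen-catalysed aerobic phenol oxidation puts oxygen para to the hydroxyl because both ortho positions are blocked, giving the symmetric quinone (no stereocentre).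

**Step 2**
Reactants: 3 mesityl oxide (4-methylpent-3-en-2-one)
Product: 5 triisopropyl[(4-methylpenta-1,3-dien-2-yl)oxy]silane, via lithium enolate 4 (not isolated)
Conditions: LiN(iPr)2, THF, −78 °C; iPr3SiOTf, −78 → 0 °C
Reagents that add atoms: triisopropylsilyl trifluoromethanesulfonate, CC(C)[Si](OS(=O)(=O)C(F)(F)F)(C(C)C)C(C)C
Why: Kinetic deprotonation of the acetyl methyl gives the cross-conjugated enolate, and O-silylation (silyl enol ether formation) gives the 2-silyloxy diene.

**Step 3** (key step)
Reactants: 2 dimethylquinone; 5 silyloxy diene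
Product: 6 cis-fused silyloxy ene-dione (4aR,8aS)-2,5,5,8a-tetramethyl-7-[(triisopropylsilyl)oxy]-4a,5,8,8a-tetrahydronaphthalene-1,4-dione
Conditions: (R)-1-(2-methylphenyl)-3,3-diphenyl-tetrahydropyrrolo[1,2-c][1,3,2]oxazaborole·HN(SO2CF3)2 (20 mol %), CH2Cl2, −78 → −40 °C
Reagents that add atoms: none
Why: Catalytic enantioselective Diels–Alder reaction (asynchronous, Mukaiyama–Michael-like) on one of the two homotopic C=C bonds: the catalyst binds the carbonyl flanked by two C–H groups, the nucleophilic CH2 terminus bonds to the methyl-bearing β-carbon (C10) and the CMe2 terminus to the adjacent CH (C5), so C5/C10 are cis by suprafacial addition and their absolute configuration is set by the catalyst; the reaction class is known but this hindered diene is untested in it.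

**Step 4**
Reactants: 7 bromofuran (3-bromofuran); 8 oxirane
Product: 10 furylethanol 2-(furan-3-yl)ethanol, via furan-3-yllithium 9 (not isolated)
Conditions: n-BuLi, THF, −78 °C; oxirane, BF3·OEt2, −78 °C; H2O
Reagents that add atoms: none
Why: Bromine–lithium exchange followed by Lewis-acid-assisted SN2 opening of the epoxide attaches the two-carbon arm at C3 of the furan.

**Step 5**
Reactants: 10 furylethanol
Product: 11 bromide 3-(2-bromoethyl)furan
Conditions: CBr4, PPh3, CH2Cl2, 0 °C
Reagents that add atoms: tetrabromomethane, BrC(Br)(Br)Br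
Why: The Appel reaction converts the primary alcohol to the bromide under neutral conditions that the furan tolerates.

**Step 6**
Reactants: 6 silyloxy ene-dione; 11 bromide
Product: 16 keto alcohol 9α-hydroxy-2-[(triisopropylsilyl)oxy]-15,16-epoxy-5β-labda-2,8(17),13(16),14-tetraen-6-one, via Grignard reagent 12 (not isolated), via organocerium reagent 13 (not isolated), via lithium dienolate 14 (not isolated), via alkoxide enolate 15 (not isolated)
Conditions: (a) 11, Mg, THF, 25 °C; CeCl3, THF, −78 °C; (b) 6, LiN(SiMe3)2, THF, −78 °C; add (a), −78 → −30 °C; AcOH, −78 °C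
Reagents that add atoms: none
Why: The amide base removes a vinylogous C17 proton, so C6 is masked as the extended dienolate and only the C9 carbonyl remains for 1,2-addition of the weakly basic organocerium reagent (enolate-protected carbonyl addition); kinetic α-protonation at C7 then leaves the 8(17)-exo-methylene, and the new C9 centre (convex-face attack expected) is erased in step 10.

**Step 7**
Reactants: 16 keto alcohol
Product: 18 diol ketone 6α,9α-dihydroxy-15,16-epoxy-5β-labda-8(17),13(16),14-trien-2-one, via silyl enol ether diol 17 (not isolated)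
Conditions: LiBH(s-Bu)3, THF, −78 °C; AcOH; Bu4NF, THF, 0 °C
Reagents that add atoms: none
Why: Bulky trialkylborohydride reduction: the axial α trajectory at C6 is blocked by the syn-axial C1 methylene of ring A (C9, now quaternary, sits equatorial on ring A), so hydride enters equatorially from the β face and gives the axial 6α-alcohol; fluoride then cleaves the silyl enol ether to the C2 ketone.

**Step 8**
Reactants: 18 diol ketone
Product: 19 furan triol 15,16-epoxy-5β-labda-8(17),13(16),14-triene-2α,6α,9α-triol
Conditions: Li, NH3(l), THF, EtOH, −78 °C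
Reagents that add atoms: none
Why: Dissolving-metal ketone reduction gives the thermodynamically preferred equatorial 2α-alcohol (the 2β-epimer would be syn-axial to the C10 and C4 methyls), whereas hydride reagents would attack equatorially and give the wrong epimer.

**Step 9**
Reactants: 19 furan triol
Product: 22 butenolide triol 2α,6α,9α-trihydroxy-5β-labda-8(17),13-dien-15,16-olide, via furan endoperoxide 20 (not isolated), via hydroxybutenolide 21 (not isolated)
Conditions: O2, hν, tetraphenylporphyrin (cat.), iPr2NEt, CH2Cl2, −78 °C; then NaBH4, EtOH, 0 °C; pH 4 buffer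
Reagents that add atoms: dioxygen, O=O
Why: Singlet-oxygen [4+2] cycloaddition to the furan, amine-directed Kornblum–DeLaMare opening at the less hindered bridgehead (C15) and borohydride reduction of the ring-opened aldehyde with relactonisation give the β-substituted butenolide; the 1,1-disubstituted alkene reacts far more slowly with singlet oxygen than the furan.

**Step 10**
Reactants: 22 butenolide triol
Product: 23 target 2α,6α,17-trihydroxy-5β-labda-8,13-dien-15,16-olide
Conditions: Ph3SiOReO3 (5 mol %), Et2O, −40 → 0 °C
Reagents that add atoms: none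
Why: Perrhenate-catalysed [3,3] 1,3-transposition of the tertiary allylic alcohol is driven by formation of the tetrasubstituted ring alkene and the primary alcohol; it moves the oxygen from C9 to C17 and leaves C2, C5, C6 and C10 untouched.

**Compound list**
1 | 2,6-dimethylphenol | Cc1cccc(C)c1O | starting material
2 | 2,6-dimethyl-1,4-benzoquinone | CC1=CC(=O)C=C(C)C1=O | intermediate
3 | mesityl oxide (4-methylpent-3-en-2-one) | CC(=O)C=C(C)C | starting material
4 | lithium 4-methylpenta-1,3-dien-2-olate | [Li+].[O-]C(=C)C=C(C)C | intermediate (not isolated)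
5 | triisopropyl[(4-methylpenta-1,3-dien-2-yl)oxy]silane | C=C(O[Si](C(C)C)(C(C)C)C(C)C)C=C(C)C | intermediate
6 | (4aR,8aS)-2,5,5,8a-tetramethyl-7-[(triisopropylsilyl)oxy]-4a,5,8,8a-tetrahydronaphthalene-1,4-dione (cis-fused; C6 and C9 ketones, 7-ene, C2 silyl enol ether) | CC1(C)C=C(O[Si](C(C)C)(C(C)C)C(C)C)C[C@]2(C)C(=O)C(C)=CC(=O)[C@H]12 | intermediate
7 | 3-bromofuran | Brc1ccoc1 | starting material
8 | oxirane | C1CO1 | starting material
9 | furan-3-yllithium | [Li]c1ccoc1 | intermediate (not isolated)
10 | 2-(furan-3-yl)ethanol | OCCc1ccoc1 | intermediate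
11 | 3-(2-bromoethyl)furan | BrCCc1ccoc1 | intermediate
12 | [2-(furan-3-yl)ethyl]magnesium bromide | Br[Mg]CCc1ccoc1 | intermediate (not isolated)
13 | dichloro[2-(furan-3-yl)ethyl]cerium | Cl[Ce](Cl)CCc1ccoc1 | intermediate (not isolated)
14 | lithium dienolate of 6 (O–C6=C7–C8=C17, C9 ketone free) | [Li+].CC1(C)C=C(O[Si](C(C)C)(C(C)C)C(C)C)C[C@]2(C)C(=O)C(=C)C=C([O-])[C@H]12 | intermediate (not isolated)
15 | C9 alkoxide (dichlorocerium) / C6 lithium dienolate adduct | [Li+].[Ce+3].[Cl-].[Cl-].CC1(C)C=C(O[Si](C(C)C)(C(C)C)C(C)C)C[C@]2(C)[C@@]([O-])(CCc3ccoc3)C(=C)C=C([O-])[C@H]12 | intermediate (not isolated)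
16 | 9α-hydroxy-2-[(triisopropylsilyl)oxy]-15,16-epoxy-5β-labda-2,8(17),13(16),14-tetraen-6-one | CC1(C)C=C(O[Si](C(C)C)(C(C)C)C(C)C)C[C@]2(C)[C@@](O)(CCc3ccoc3)C(=C)CC(=O)[C@H]12 | intermediate
17 | 2-[(triisopropylsilyl)oxy]-15,16-epoxy-5β-labda-2,8(17),13(16),14-tetraene-6α,9α-diol | CC1(C)C=C(O[Si](C(C)C)(C(C)C)C(C)C)C[C@]2(C)[C@@](O)(CCc3ccoc3)C(=C)C[C@H](O)[C@H]12 | intermediate (not isolated)
18 | 6α,9α-dihydroxy-15,16-epoxy-5β-labda-8(17),13(16),14-trien-2-one | CC1(C)CC(=O)C[C@]2(C)[C@@](O)(CCc3ccoc3)C(=C)C[C@H](O)[C@H]12 | intermediate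
19 | 15,16-epoxy-5β-labda-8(17),13(16),14-triene-2α,6α,9α-triol | CC1(C)C[C@H](O)C[C@]2(C)[C@@](O)(CCc3ccoc3)C(=C)C[C@H](O)[C@H]12 | intermediate
20 | furan endoperoxide of 19 (2,3,7-trioxabicyclo[2.2.1]hept-5-ene; both bridgehead epimers) | CC1(C)C[C@H](O)C[C@]2(C)[C@@](O)(CCC3=CC4OOC3O4)C(=C)C[C@H](O)[C@H]12 | intermediate (not isolated)
21 | 2α,6α,9α,16-tetrahydroxy-5β-labda-8(17),13-dien-15,16-olide (γ-hydroxybutenolide, both C16 epimers) | CC1(C)C[C@H](O)C[C@]2(C)[C@@](O)(CCC3=CC(=O)OC3O)C(=C)C[C@H](O)[C@H]12 | intermediate (not isolated)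
22 | 2α,6α,9α-trihydroxy-5β-labda-8(17),13-dien-15,16-olide | CC1(C)C[C@H](O)C[C@]2(C)[C@@](O)(CCC3=CC(=O)OC3)C(=C)C[C@H](O)[C@H]12 | intermediate
23 | 4-{2-[(4S,4aR,7S,8aS)-4,7-dihydroxy-2-(hydroxymethyl)-5,5,8a-trimethyl-3,4,4a,5,6,7,8,8a-octahydronaphthalen-1-yl]ethyl}furan-2(5H)-one | CC1(C)C[C@H](O)C[C@]2(C)C(CCC3=CC(=O)OC3)=C(CO)C[C@H](O)[C@H]12 | target

**Totals**
Total step count: 10. Longest linear sequence: 7 steps (1 → 2 → 6 → 16 → 18 → 19 → 22 → 23, i.e. steps 1, 3, 6, 7, 8, 9, 10).

**Three steps most likely to fail**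

Step 3. The diene carries a (Z)-methyl that disfavours the s-cis form and must create the quaternary C4 next to C5 with high enantioselectivity. The fallback sets out from 2 and 5 and returns at 6. The first C–C bond (C1–C10) is made as a separate intermolecular Mukaiyama–Michael addition under the same chiral oxazaborolidinium activation, allowed to stop after silyl transfer at the open-chain silyloxy dienone F1. Ring A is then closed in a second operation by an intramolecular silyl-transfer Mukaiyama–Michael addition of C5 onto the β,β-dimethyl enone (HN(SO2CF3)2, 5 mol %, CH2Cl2, −40 °C), which regenerates the C2 silyl enol ether and gives 6.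

Step 6. The one-pot sequence depends on clean C17 deprotonation, addition to a hindered carbonyl in a dianionic species, and kinetic C7 protonation. The fallback sets out from 6 and returns at 17. The dienolate 14 is simply quenched (AcOH, −78 °C) to give the deconjugated exo-methylene dione F2. Its saturated C6 ketone is reduced from the β face with LiAlH(Ot-Bu)3 (THF, −78 → −40 °C), leaving the hindered cross-conjugated C9 enone, to give the hydroxy enone F3. An excess of organocerium reagent 13 then adds 1,2 to C9 to give 17, which is desilylated as in step 7.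

Step 10. The tertiary allylic alcohol may eliminate or be trapped by the C6 hydroxyl instead of transposing. The fallback sets out from 22 and returns at 23. The allylic system is ionised through a π-allylpalladium intermediate (Pd(PPh3)4, zerovalent palladium, 5 mol %, benzoic acid, THF, 50 °C), with reversible capture by benzoate at the unhindered primary terminus, to give the 17-benzoate F4. Mild methanolysis (K2CO3, MeOH, 0 °C) then gives 23.

**Further compounds**
F1 | step 3 | (S)-2,6-dimethyl-6-(4-methyl-2-oxopent-3-en-1-yl)-4-[(triisopropylsilyl)oxy]cyclohexa-2,4-dien-1-one | CC(C)=CC(=O)C[C@@]1(C)C=C(O[Si](C(C)C)(C(C)C)C(C)C)C=C(C)C1=O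
F2 | step 6 | (4aR,8aS)-5,5,8a-trimethyl-2-methylidene-7-[(triisopropylsilyl)oxy]-2,3,4a,5,8,8a-hexahydronaphthalene-1,4-dione | CC1(C)C=C(O[Si](C(C)C)(C(C)C)C(C)C)C[C@]2(C)C(=O)C(=C)CC(=O)[C@H]12
F3 | step 6 | 6α-hydroxy analogue of F2 (C6 carbinol, C9 exo-methylene enone, C2 silyl enol ether) | CC1(C)C=C(O[Si](C(C)C)(C(C)C)C(C)C)C[C@]2(C)C(=O)C(=C)C[C@H](O)[C@H]12
F4 | step 10 | 17-O-benzoyl-2α,6α,17-trihydroxy-5β-labda-8,13-dien-15,16-olide | CC1(C)C[C@H](O)C[C@]2(C)C(CCC3=CC(=O)OC3)=C(COC(=O)c3ccccc3)C[C@H](O)[C@H]12
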